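The plan treats the cyclohexadienone ring (C5–C10) as a 2-methoxycyclohex-2-enone that lacks only the C9=C10 double bond. Spiro atom C5 is treated as the α-carbon of a lactone whose carbonyl C1 belongs to the future oxolane ring (C1, O2, C3–C5). A Robinson spiroannulation of an α-formyl lactone with 1-methoxybut-3-en-2-one then makes C5–C10 and C6=C7. It closes the carbocycle and fixes quaternary C5 in one operation, steered by the C4 substituent. The precursor is a trans-3-aryl-4-(pivaloyloxymethyl)butyrolactone bearing the formyl group (future C6) on C5, obtained through an Evans aldol. A second Evans aldol sets C1 and C1′, and benzylic ring closure restores the oxolane.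

Key step: step 10

Remark: atom labels C1–C10 follow the 2-oxaspiro[4.5]decane numbering of the target (C1 side-chain carbon, O2, C3 aryl carbon, C4, spiro C5, C7 methoxy carbon, C8 carbonyl) and are kept for the same atoms in every precursor. C1′ is the aryloxy-bearing side-chain carbon. Centres that are mixtures and vanish later are drawn without configuration.

Step 1
Reactants: 1 vanillin
Product: 2 3-methoxy-4-(triisopropylsilyloxy)benzaldehyde
Conditions: TIPSCl, imidazole, DMF, rt
Reagents that add atoms: triisopropylsilyl chloride, CC(C)[Si](Cl)(C(C)C)C(C)C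
Why: Imidazole-promoted silylation of the phenol; the TIPS aryl ether is chosen because it resists the basic steps 5, 8 and 11 better than a TBS aryl ether and still leaves with fluoride at the end.

Step 2
Reactants: 3 mono-tert-butyl succinate; 4 (S)-4-benzyl-1,3-oxazolidin-2-one
Product: 6 tert-butyl 4-[(4S)-4-benzyl-2-oxo-1,3-oxazolidin-3-yl]-4-oxobutanoate, via mixed pivalic anhydride 5 (not isolated)
Conditions: PivCl, Et3N, THF, −20 °C; then 4, LiCl, −20 °C → rt
Reagents that add atoms: none
Why: N-Acylation of the oxazolidinone through a mixed anhydride, which is attacked at the less hindered succinyl carbonyl and leaves the tert-butyl ester untouched.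

Step 3
Reactants: 6 succinate imide; 2 silylated vanillin
Product: 9 tert-butyl (3S,4S)-3-[(4S)-4-benzyl-2-oxo-1,3-oxazolidine-3-carbonyl]-4-hydroxy-4-[3-methoxy-4-(triisopropylsilyloxy)phenyl]butanoate, via Z-boron enolate 7 (not isolated), via boron aldolate 8 (not isolated)
Conditions: Bu2BOTf, iPr2NEt, CH2Cl2, 0 °C; 2, −78 → 0 °C; pH 7 buffer, MeOH, H2O2, 0 °C
Reagents that add atoms: none
Why: Evans syn-aldol reaction, in which the Z-boron enolate reacts through a chair Zimmerman–Traxler transition state on the face away from the benzyl group of the (S)-auxiliary and so sets C4 and C3 as the (S,S) syn pair.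

Step 4
Reactants: 9 syn-aldol adduct
Product: 10 (4S)-4-benzyl-3-{(2S,3S)-2-[3-methoxy-4-(triisopropylsilyloxy)phenyl]-5-oxooxolane-3-carbonyl}-1,3-oxazolidin-2-one (trans lactone)
Conditions: TFA, CH2Cl2, 0 °C → rt
Reagents that add atoms: none
Why: Acidolysis of the tert-butyl ester and lactonisation of the C3 hydroxyl; the syn aldol maps onto the trans-3,4-disubstituted lactone, which is also the more stable isomer should C3 ionise reversibly.

Step 5
Reactants: 10 lactone imide
Product: 11 (2S,3S)-2-[3-methoxy-4-(triisopropylsilyloxy)phenyl]-5-oxooxolane-3-carboxylic acid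
Conditions: LiOH, H2O2, THF/H2O, 0 °C; Na2SO3; HCl to pH 2
Reagents that add atoms: hydrogen peroxide (as lithium hydroperoxide), OO
Why: Hydroperoxide cleavage of the N-acyl oxazolidinone at the exocyclic carbonyl; any lactone opened by base recloses on acidification because only this five-membered lactone can form.

Step 6
Reactants: 11 lactone acid
Product: 12 (4R,5S)-4-(hydroxymethyl)-5-[3-methoxy-4-(triisopropylsilyloxy)phenyl]oxolan-2-one
Conditions: BH3·SMe2, THF, 0 °C → rt; MeOH
Reagents that add atoms: none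
Why: Chemoselective borane reduction of a carboxylic acid beside a lactone, run without base so that translactonisation onto the new primary alcohol is avoided.

Step 7
Reactants: 12 hydroxymethyl lactone
Product: 13 {(2S,3R)-2-[3-methoxy-4-(triisopropylsilyloxy)phenyl]-5-oxooxolan-3-yl}methyl pivalate
Conditions: PivCl, pyridine, DMAP (cat.), CH2Cl2, 0 °C → rt
Reagents that add atoms: pivaloyl chloride, CC(C)(C)C(=O)Cl
Why: DMAP-catalysed esterification; the pivalate has no α-hydrogen, tolerates LDA at −78 °C, shields one face of C5 and will be removed without an extra step by the hydride in step 11.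

Step 8
Reactants: 13 lactone pivalate
Product: 15 {(2S,3R)-4-formyl-2-[3-methoxy-4-(triisopropylsilyloxy)phenyl]-5-oxooxolan-3-yl}methyl pivalate (C5 epimers in equilibrium with the hydroxymethylene enol), via lithium lactone enolate 14 (not isolated)
Conditions: LDA, THF, −78 °C; HCO2CH2CF3, −78 °C; AcOH
Reagents that add atoms: 2,2,2-trifluoroethyl formate, O=COCC(F)(F)F
Why: Crossed Claisen formylation of the kinetic lactone enolate with an activated formate; the released trifluoroethoxide is too poor a nucleophile to open the lactone, and the product rests as its stabilised enolate until the acid quench.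

Step 9
Reactants: 16 methyl methoxyacetate
Product: 18 1-methoxybut-3-en-2-one, via Weinreb amide 17 (not isolated)
Conditions: MeNHOMe·HCl, iPrMgCl, THF, −20 °C; CH2=CHMgBr, 0 °C; poured into cold 2 M HCl; kept as a BHT-stabilised ether solution
Reagents that add atoms: vinylmagnesium bromide, C=C[Mg]Br
Why: Weinreb ketone synthesis in one flask; the chelated adduct of the amide with the vinyl Grignard reagent resists over-addition, and the inverse acid quench keeps the freed amine protonated so that it cannot add to the enone.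

Step 10
Reactants: 15 α-formyl lactone; 18 1-methoxybut-3-en-2-one
Product: 21 {(3S,4R,5S)-7-methoxy-3-[3-methoxy-4-(triisopropylsilyloxy)phenyl]-1,8-dioxo-2-oxaspiro[4.5]dec-6-en-4-yl}methyl pivalate, via Michael adduct 19 (not isolated), via cyclic aldol 20 (not isolated)
Conditions: 18 (1.5 equiv), Et3N (10 mol %), toluene, 0 °C → rt; then Bn2NH·TFA (30 mol %), 4 Å MS, 50 °C
Reagents that add atoms: none
Why: Catalytic Et3N deprotonates the enolised 1,3-dicarbonyl unit of 15 and C5 adds to the terminal carbon of 18 (Michael addition, C5–C10) to give keto aldehyde 19, after which the ammonium salt promotes attack of C7, the methoxy-bearing α-carbon of the ketone, on the formyl carbon C6 (aldol 20) and loss of water to the conjugated 2-methoxyenone. This is the Robinson annulation of an α-formyl carbonyl compound with a vinyl ketone, here with methoxymethyl vinyl ketone as the four-carbon partner. The carbocycle closes in the 6-(enolendo)-exo-trig mode, and the other enol carbon, C9, could only form a cyclobutane, so regiochemistry is not in question. The one new stereocentre, quaternary C5, is controlled by C4: the acceptor reaches the planar enolate on the face opposite the pivaloyloxymethyl group, the normal sense for β-substituted butyrolactone enolates, which places C10 anti and C6 syn to that group (5S). The step needs C- over O-alkylation, secured because an oxa-Michael adduct reverts, and ring closure faster than retro-Claisen loss of the formyl group, secured by excluding alkoxide, hydroxide and strongly nucleophilic amines. The lactone and pivalate carbonyls are too poor as aldol acceptors to compete, and because the ring is still one double bond short of a dienone the new quaternary centre has no aromatisation pathway.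

Step 11
Reactants: 21 spiro lactone enone
Product: 23 (4S)-4-{(1S,2R)-1,3-dihydroxy-1-[3-methoxy-4-(triisopropylsilyloxy)phenyl]propan-2-yl}-4-(hydroxymethyl)-2-methoxycyclohex-2-en-1-one, via lithium dienolate 22 (not isolated)
Conditions: LDA (1.1 equiv), THF, −78 °C; LiAlH4, −78 → 0 °C; EtOAc at −78 °C, then aq. Rochelle salt/pH 7 buffer
Reagents that add atoms: none
Why: Protection of a ketone as its enolate during hydride reduction of esters; only C9 carries acidic hydrogens, the cross-conjugated dienolate is inert to LiAlH4 while lactone and pivalate are reduced, and destroying excess hydride with ethyl acetate before protonation returns the enone.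

Step 12
Reactants: 23 enone triol
Product: 24 (4S)-4-(hydroxymethyl)-2-methoxy-4-{(4S,5R)-4-[3-methoxy-4-(triisopropylsilyloxy)phenyl]-2,2-dimethyl-1,3-dioxan-5-yl}cyclohex-2-en-1-one
Conditions: Me2C(OMe)2, PPTS (5 mol %), CH2Cl2, rt
Reagents that add atoms: 2,2-dimethoxypropane, COC(C)(C)OC
Why: Acetonide formation by transacetalisation; only the C3 hydroxyl and the C4 hydroxymethyl group are 1,3-related and can give a six-membered ring, PPTS is too weak to ionise the benzylic alcohol, and the neopentyl C1 alcohol stays free.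

Step 13
Reactants: 24 acetonide alcohol
Product: 25 (1S)-3-methoxy-1-{(4S,5R)-4-[3-methoxy-4-(triisopropylsilyloxy)phenyl]-2,2-dimethyl-1,3-dioxan-5-yl}-4-oxocyclohex-2-ene-1-carbaldehyde
Conditions: DMP, CH2Cl2, 0 °C → rt
Reagents that add atoms: none
Why: Dess–Martin oxidation of the primary alcohol under nearly neutral conditions to an aldehyde that has no α-hydrogen and so cannot epimerise.

Step 14
Reactants: 26 methyl 3-(4-hydroxy-3-methoxyphenyl)propanoate
Product: 27 methyl 3-[4-(2-tert-butoxy-2-oxoethoxy)-3-methoxyphenyl]propanoate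
Conditions: BrCH2CO2tBu, K2CO3, acetone, reflux
Reagents that add atoms: tert-butyl bromoacetate, CC(C)(C)OC(=O)CBr
Why: Williamson ether synthesis of the phenoxide with an activated α-bromo ester.

Step 15
Reactants: 27 diester
Product: 28 2-[2-methoxy-4-(3-methoxy-3-oxopropyl)phenoxy]acetic acid
Conditions: TFA, CH2Cl2, rt
Reagents that add atoms: none
Why: Acidolysis of the tert-butyl ester by loss of isobutene, which leaves the methyl ester intact.

Step 16
Reactants: 28 aryloxyacetic acid; 29 (R)-4-benzyl-1,3-oxazolidin-2-one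
Product: 31 methyl 3-(4-{2-[(4R)-4-benzyl-2-oxo-1,3-oxazolidin-3-yl]-2-oxoethoxy}-3-methoxyphenyl)propanoate, via mixed pivalic anhydride 30 (not isolated)
Conditions: PivCl, Et3N, THF, −20 °C; then 29, LiCl, −20 °C → rt
Reagents that add atoms: none
Why: N-Acylation of the oxazolidinone through a mixed anhydride, as in step 2.

Step 17
Reactants: 31 aryloxyacetyl imide; 25 aldehyde
Product: 34 syn-glycolate aldol adduct (1S,1′R) with free C1 hydroxyl and C1′ bearing the aryloxy group and the imide carbonyl, via Z-boron enolate 32 (not isolated), via boron aldolate 33 (not isolated)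
Conditions: 31 (1.3 equiv), Bu2BOTf, Et3N, CH2Cl2, −78 → 0 °C; 25, −78 → 0 °C; pH 7 buffer, MeOH, H2O2, 0 °C
Reagents that add atoms: none
Why: Evans syn-glycolate aldol reaction; the boron enolate adds to the aldehyde far faster than to the enone carbonyl through a Zimmerman–Traxler chair, and the (R)-auxiliary dictates the threo C1–OH/C1′–OAr pair over the weak bias of the α-quaternary aldehyde.

Step 18
Reactants: 34 aldol adduct
Product: 35 (1S,3S,4R,5S)-2-oxaspiro[4.5]dec-6-en-8-one with 7-methoxy and 4-hydroxymethyl groups plus the 3-aryl group and the (1′R) aryloxy imide side chain on C1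
Conditions: CSA (20 mol %), CH2Cl2, 0 °C → rt
Reagents that add atoms: none
Why: Acid-catalysed benzylic SN1 etherification of the kind used for 2-aryltetrahydrofuran lignans; the C3–O bond of the dioxane ionises to the aryl-stabilised cation, the C1 hydroxyl closes the five-membered ring with loss of acetone, and reversible closure puts the aryl group trans to both the C4 and the C1 substituents, which restores (3S).

Step 19
Reactants: 35 spiro enone imide
Product: 36 tetraol (1S,3S,4R,5S,1′S) with C8 hydroxyl as an epimer mixture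
Conditions: LiBH4, MeOH, THF, 0 °C → rt
Reagents that add atoms: none
Why: Reductive removal of the auxiliary with LiBH4, which in the same operation reduces the methyl ester to the 3-hydroxypropyl chain and the enone carbonyl by 1,2-addition to a C8 alcohol of irrelevant configuration.

Step 20
Reactants: 36 tetraol
Product: 37 enone triol (9,10-dihydro derivative of the target as its phenol TIPS ether)
Conditions: activated MnO2, CH2Cl2/acetone, rt
Reagents that add atoms: none
Why: Chemoselective MnO2 oxidation of the allylic alcohol, which leaves the three saturated primary alcohols and the benzylic ether alone.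

Step 21
Reactants: 37 enone triol
Product: 39 dienone tris(trimethylsilyl) ether, via silyl dienol ether 38 (not isolated)
Conditions: TMSOTf, Et3N, CH2Cl2, 0 °C; then Pd(OAc)2, MeCN, rt
Reagents that add atoms: trimethylsilyl triflate, C[Si](C)(C)OS(=O)(=O)C(F)(F)F
Why: Saegusa–Ito oxidation; enolisation can only occur toward C9, the silylating agent caps the three primary alcohols at the same time, and the oxo-π-allylpalladium species loses a C10 hydrogen to give the cross-conjugated dienone without strong acid or base.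

Step 22
Reactants: 39 silylated dienone
Product: 40 target CNP0252711.1
Conditions: TBAF, AcOH (1:1), THF, 0 °C → rt
Reagents that add atoms: none
Why: Fluoride desilylation buffered with acetic acid, so that neither phenoxide-triggered opening of the benzylic ether nor acid-induced aromatisation of the dienone is provoked.

Compound list
1 | vanillin | COc1cc(C=O)ccc1O | starting material
2 | 3-methoxy-4-(triisopropylsilyloxy)benzaldehyde | COc1cc(C=O)ccc1O[Si](C(C)C)(C(C)C)C(C)C | intermediate
3 | mono-tert-butyl succinate | OC(=O)CCC(=O)OC(C)(C)C | starting material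
4 | (S)-4-benzyl-1,3-oxazolidin-2-one | O=C1N[C@@H](Cc2ccccc2)CO1 | starting material
5 | mixed pivalic anhydride of 3 | CC(C)(C)OC(=O)CCC(=O)OC(=O)C(C)(C)C | intermediate
6 | succinate imide | CC(C)(C)OC(=O)CCC(=O)N1[C@@H](Cc2ccccc2)COC1=O | intermediate
7 | (Z)-dibutylboron enolate of 6 | CC(C)(C)OC(=O)C/C=C(\OB(CCCC)CCCC)N1[C@@H](Cc2ccccc2)COC1=O | intermediate
8 | dibutylboron aldolate | CC(C)(C)OC(=O)C[C@H](C(=O)N1[C@@H](Cc2ccccc2)COC1=O)[C@@H](c1ccc(O[Si](C(C)C)(C(C)C)C(C)C)c(OC)c1)OB(CCCC)CCCC | intermediate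
9 | (3S,4S) syn-aldol adduct | CC(C)(C)OC(=O)C[C@H](C(=O)N1[C@@H](Cc2ccccc2)COC1=O)[C@@H](c1ccc(O[Si](C(C)C)(C(C)C)C(C)C)c(OC)c1)O | intermediate
10 | trans lactone imide | O=C1C[C@H](C(=O)N2[C@@H](Cc3ccccc3)COC2=O)[C@@H](c2ccc(O[Si](C(C)C)(C(C)C)C(C)C)c(OC)c2)O1 | intermediate
11 | trans lactone acid | O=C1C[C@H](C(=O)O)[C@@H](c2ccc(O[Si](C(C)C)(C(C)C)C(C)C)c(OC)c2)O1 | intermediate
12 | trans hydroxymethyl lactone | O=C1C[C@H](CO)[C@@H](c2ccc(O[Si](C(C)C)(C(C)C)C(C)C)c(OC)c2)O1 | intermediate
13 | trans lactone pivalate | O=C1C[C@H](COC(=O)C(C)(C)C)[C@@H](c2ccc(O[Si](C(C)C)(C(C)C)C(C)C)c(OC)c2)O1 | intermediate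
14 | lithium enolate of 13 | [Li]OC1=C[C@H](COC(=O)C(C)(C)C)[C@@H](c2ccc(O[Si](C(C)C)(C(C)C)C(C)C)c(OC)c2)O1 | intermediate
15 | α-formyl trans lactone (C5 epimers and enol) | O=CC1[C@H](COC(=O)C(C)(C)C)[C@@H](c2ccc(O[Si](C(C)C)(C(C)C)C(C)C)c(OC)c2)OC1=O | intermediate
16 | methyl methoxyacetate | COCC(=O)OC | starting material
17 | N,2-dimethoxy-N-methylacetamide | COCC(=O)N(C)OC | intermediate
18 | 1-methoxybut-3-en-2-one | COCC(=O)C=C | intermediate
19 | (5S) Michael adduct, keto aldehyde | O=C[C@]1(CCC(=O)COC)[C@H](COC(=O)C(C)(C)C)[C@@H](c2ccc(O[Si](C(C)C)(C(C)C)C(C)C)c(OC)c2)OC1=O | intermediate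
20 | cyclic aldol, 6-hydroxy-7-methoxy ketone | COC1C(O)[C@]2(CCC1=O)[C@H](COC(=O)C(C)(C)C)[C@@H](c3ccc(O[Si](C(C)C)(C(C)C)C(C)C)c(OC)c3)OC2=O | intermediate
21 | (3S,4R,5S) spiro lactone 2-methoxycyclohexenone | COC1=C[C@]2(CCC1=O)[C@H](COC(=O)C(C)(C)C)[C@@H](c3ccc(O[Si](C(C)C)(C(C)C)C(C)C)c(OC)c3)OC2=O | intermediate
22 | lithium dienolate of 21 | COC1=C[C@]2(CC=C1O[Li])[C@H](COC(=O)C(C)(C)C)[C@@H](c3ccc(O[Si](C(C)C)(C(C)C)C(C)C)c(OC)c3)OC2=O | intermediate
23 | enone triol | COC1=C[C@](CO)(CCC1=O)[C@H](CO)[C@@H](c2ccc(O[Si](C(C)C)(C(C)C)C(C)C)c(OC)c2)O | intermediate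
24 | acetonide alcohol | COC1=C[C@](CO)(CCC1=O)[C@@H]2COC(C)(C)O[C@@H]2c3ccc(O[Si](C(C)C)(C(C)C)C(C)C)c(OC)c3 | intermediate
25 | acetonide aldehyde | COC1=C[C@](C=O)(CCC1=O)[C@@H]2COC(C)(C)O[C@@H]2c3ccc(O[Si](C(C)C)(C(C)C)C(C)C)c(OC)c3 | intermediate
26 | methyl 3-(4-hydroxy-3-methoxyphenyl)propanoate | COC(=O)CCc1ccc(O)c(OC)c1 | starting material
27 | tert-butyl aryloxyacetate | COC(=O)CCc1ccc(OCC(=O)OC(C)(C)C)c(OC)c1 | intermediate
28 | aryloxyacetic acid | COC(=O)CCc1ccc(OCC(=O)O)c(OC)c1 | intermediate
29 | (R)-4-benzyl-1,3-oxazolidin-2-one | O=C1N[C@H](Cc2ccccc2)CO1 | starting material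
30 | mixed pivalic anhydride of 28 | COC(=O)CCc1ccc(OCC(=O)OC(=O)C(C)(C)C)c(OC)c1 | intermediate
31 | aryloxyacetyl imide | COC(=O)CCc1ccc(OCC(=O)N2[C@H](Cc3ccccc3)COC2=O)c(OC)c1 | intermediate
32 | (Z)-dibutylboron enolate of 31 | COC(=O)CCc1ccc(O/C=C(\OB(CCCC)CCCC)N2[C@H](Cc3ccccc3)COC2=O)c(OC)c1 | intermediate
33 | dibutylboron aldolate | COC1=C[C@]([C@H](OB(CCCC)CCCC)[C@H](C(=O)N2[C@H](Cc3ccccc3)COC2=O)Oc2ccc(CCC(=O)OC)cc2OC)(CCC1=O)[C@@H]2COC(C)(C)O[C@@H]2c3ccc(O[Si](C(C)C)(C(C)C)C(C)C)c(OC)c3 | intermediate
34 | (1S,1′R) syn-glycolate aldol adduct | COC1=C[C@]([C@H](O)[C@H](C(=O)N2[C@H](Cc3ccccc3)COC2=O)Oc2ccc(CCC(=O)OC)cc2OC)(CCC1=O)[C@@H]2COC(C)(C)O[C@@H]2c3ccc(O[Si](C(C)C)(C(C)C)C(C)C)c(OC)c3 | intermediate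
35 | (1S,3S,4R,5S,1′R) spiro enone imide | COC1=C[C@]2(CCC1=O)[C@H](CO)[C@@H](c3ccc(O[Si](C(C)C)(C(C)C)C(C)C)c(OC)c3)O[C@@H]2[C@H](C(=O)N3[C@H](Cc4ccccc4)COC3=O)Oc3ccc(CCC(=O)OC)cc3OC | intermediate
36 | tetraol (C8 epimers) | COC1=C[C@]2(CCC1O)[C@H](CO)[C@@H](c3ccc(O[Si](C(C)C)(C(C)C)C(C)C)c(OC)c3)O[C@@H]2[C@H](CO)Oc3ccc(CCCO)cc3OC | intermediate
37 | enone triol, phenol TIPS ether | COC1=C[C@]2(CCC1=O)[C@H](CO)[C@@H](c3ccc(O[Si](C(C)C)(C(C)C)C(C)C)c(OC)c3)O[C@@H]2[C@H](CO)Oc3ccc(CCCO)cc3OC | intermediate
38 | trimethylsilyl dienol ether, tris-TMS ether | COC1=C[C@]2(CC=C1O[Si](C)(C)C)[C@H](CO[Si](C)(C)C)[C@@H](c3ccc(O[Si](C(C)C)(C(C)C)C(C)C)c(OC)c3)O[C@@H]2[C@H](CO[Si](C)(C)C)Oc3ccc(CCCO[Si](C)(C)C)cc3OC | intermediate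
39 | dienone tris-TMS ether, phenol TIPS ether | COC1=C[C@]2(C=CC1=O)[C@H](CO[Si](C)(C)C)[C@@H](c3ccc(O[Si](C(C)C)(C(C)C)C(C)C)c(OC)c3)O[C@@H]2[C@H](CO[Si](C)(C)C)Oc3ccc(CCCO[Si](C)(C)C)cc3OC | intermediate
40 | CNP0252711.1, (1S,3S,4R,5S,1′S) | COC1=C[C@]2(C=CC1=O)[C@H](CO)[C@@H](c1ccc(O)c(OC)c1)O[C@@H]2[C@H](CO)Oc1ccc(CCCO)cc1OC | target

Total step count: 22. Longest linear sequence: 17 steps from vanillin (steps 1, 3–8, 10–13, 17–22).

Steps most likely to fail

Step 10. The formyl group may be lost from the quaternary Michael adduct by retro-Claisen cleavage while the aldol closure lags, and the vinyl ketone may polymerise. The fallback sets out from 15 and comes back at 21; it closes the ring by olefination instead of aldol condensation.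
- Conjugate addition of 15 to acrolein (cat. Et3N, CH2Cl2, 0 °C) should give, under the same facial control, the dialdehyde F1.
- Lithiated dimethyl (methoxymethyl)phosphonate (LDA, THF, −78 °C) should add only to the unhindered chain aldehyde and give the hydroxy phosphonate F2.
- Dess–Martin oxidation leads to the keto phosphonate F3.
- An intramolecular Horner–Wadsworth–Emmons reaction under Masamune–Roush conditions (LiCl, iPr2NEt, MeCN) joins C7 to the formyl carbon and delivers 21.

Step 11. Incomplete or reversible enolisation would let hydride reach C8, so the enone would be over-reduced to the acid-labile methoxy allylic alcohol. The fallback sets out from 21 and comes back at 23; it uses an isolable covalent mask.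
- TESOTf and Et3N (CH2Cl2, 0 °C) convert the ketone into the triethylsilyl dienol ether F4, purified on amine-deactivated silica.
- LiAlH4 (THF, 0 °C) reduces lactone and pivalate to the silyl dienol ether triol F5.
- AcOH/THF/H2O at 0 °C cleaves the enol silane, without touching the benzylic alcohol, to give 23.

Step 18. The C3–O bond may ionise slowly, because a silyloxy group is only a moderate donor. Loss of H-4 to a styrene or acid-promoted C1–C5 cleavage (vinylogous retro-aldol) could then compete. The fallback sets out from 34 and comes back at 35; it closes the ring through a quinone methide.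
- TBAF/AcOH (THF, 0 °C) frees the phenol acetonide F6.
- The p-hydroxybenzyl C3–O bond of F6 ionises under PPTS (CH2Cl2, rt) to the p-quinone methide, which the C1 hydroxyl traps in a 1,6-addition with the same trans preference, giving the spiro enone phenol F7.
- Selective silylation of the phenoxide (TIPSCl, DBU, 1 equiv each, CH2Cl2, 0 °C) returns 35.

Further compounds
F1 | step 10 | (5S) dialdehyde, 5-formyl-5-(3-oxopropyl) lactone pivalate | O=C[C@]1(CCC=O)[C@H](COC(=O)C(C)(C)C)[C@@H](c2ccc(O[Si](C(C)C)(C(C)C)C(C)C)c(OC)c2)OC1=O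
F2 | step 10 | hydroxy phosphonate (carbinol and phosphonate carbons as mixtures) | O=C[C@]1(CCC(O)C(OC)P(=O)(OC)OC)[C@H](COC(=O)C(C)(C)C)[C@@H](c2ccc(O[Si](C(C)C)(C(C)C)C(C)C)c(OC)c2)OC1=O
F3 | step 10 | keto phosphonate | O=C[C@]1(CCC(=O)C(OC)P(=O)(OC)OC)[C@H](COC(=O)C(C)(C)C)[C@@H](c2ccc(O[Si](C(C)C)(C(C)C)C(C)C)c(OC)c2)OC1=O
F4 | step 11 | triethylsilyl dienol ether of 21 | COC1=C[C@]2(CC=C1O[Si](CC)(CC)CC)[C@H](COC(=O)C(C)(C)C)[C@@H](c3ccc(O[Si](C(C)C)(C(C)C)C(C)C)c(OC)c3)OC2=O
F5 | step 11 | silyl dienol ether triol | COC1=C[C@](CO)(CC=C1O[Si](CC)(CC)CC)[C@H](CO)[C@@H](c2ccc(O[Si](C(C)C)(C(C)C)C(C)C)c(OC)c2)O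
F6 | step 18 | phenol acetonide (34 without TIPS) | COC1=C[C@]([C@H](O)[C@H](C(=O)N2[C@H](Cc3ccccc3)COC2=O)Oc2ccc(CCC(=O)OC)cc2OC)(CCC1=O)[C@@H]2COC(C)(C)O[C@@H]2c3ccc(O)c(OC)c3
F7 | step 18 | spiro enone phenol (35 without TIPS) | COC1=C[C@]2(CCC1=O)[C@H](CO)[C@@H](c3ccc(O)c(OC)c3)O[C@@H]2[C@H](C(=O)N3[C@H](Cc4ccccc4)COC3=O)Oc3ccc(CCC(=O)OC)cc3OC
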